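- What is left in the north-east run, which is this very flask followed so far, after 1.33 min is a starting material reading of 0%, a slowly sinking isomer of the product, and a target near the scatter: 0.7% at 3.00 min, against a scatter of 0.5 percentage points.

- north-east: starting material 0.50 mM; protic impurity 0.025 mM; the very flask that is asked about, followed so far
- flask: starting material 0.50 mM; protic impurity 0.0250 mM; time 8.0 min

north-east run (percent of the starting material charged)

| time / min | isomer of the product / % | target / % | starting material / % |
|---|---|---|---|
| 0.500 | 28.5 | 11.4 | 5.6 |
| 1.00 | 30.5 | 1.9 | 0.4 |
| 1.33 | 29.7 | 1.3 | 0 |
| 2.00 | 27.3 | 0.1 | 0 |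
| 2.50 | 26.1 | 0.6 | 0 |
| 3.00 | 24.9 | 0.7 | 0.2 |

(readings scatter by 0.5 percentage points)

- share of isomer of the product in isomer of the product plus target at 0.40 s
- share of isomer of the product in isomer of the product plus target at 12 s
- share of isomer of the product in isomer of the product plus target at 8.0 min
- which of isomer of the product and target there is more of at 8.0 min



- A late target reading is too faint to give the share directly, so it has to be reckoned. Once starting material reads 0%, target can be fed from the isomer. If the isomer's loss passes through target, target made equals target lost (the steady-state balance), and time drops out of the comparison.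
- The isomer falls at 0.106 min⁻¹ between 1.33 min and 3.00 min, and target falls at 3.58 min⁻¹ between 0.500 min and 1.00 min.
- Because target is lost much faster than the isomer, late target stays a small fraction of the isomer. This fraction is the tail ratio, the late target per isomer, reckoned as the isomer's loss rate over target's: 2.95%.
- Starting material still read 5.6% at 0.500 min, so target was being fed while it fell. Its own loss may well be faster, so the tail ratio may lie high.
- My own number for 8.0 min is therefore a share of about 97.1%, with the isomer ahead. The ratio needs starting material gone, so it gives no word on 0.40 s or 12 s.
- Your forecast gives 44% (25% to 60%) at 0.40 s, 56% (45% to 68%) at 12 s, and 98% (92% to 100%) at 8.0 min, slightly above my number, with isomer of the product ahead. It adds: “The protic impurity's early role is uncertain, so the early ranges are wide.”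
- The flask gives 19.2% at 0.40 s, below the forecast's range, then 46.0% at 12 s and 98.5% at 8.0 min, with isomer of the product ahead, 16.4% against 0.256%.

    starting material ⇌ other conformer (K = 0.0500, k = 0.0400 s⁻¹)
    starting material → target (k = 0.0640 s⁻¹)
    other conformer → isomer of the product (k = 3.00 s⁻¹)
    target ⇌ isomer of the product (K = 1.10, k = 0.00160 s⁻¹)
    other conformer + protic impurity → quenched substrate (k = 13000 L mol⁻¹ s⁻¹)
    starting material → decomposition product (k = 1.40 × 10⁻⁴ s⁻¹)
    target → over-reaction product (k = 0.0930 s⁻¹)

- In this flask, target per isomer at 8.00 min is 1.56%, below the reckoned 2.95%. The scheme's steps between target and isomer, and from target to over-reaction product, hold no protic impurity, so the neighbour flask, charged with 0.10 mM instead of 0.0250 mM, is reckoned with the same 2.95%: a share of about 97.1%. The neighbour flask makes more quenched substrate, 8.53% against 2.44%, and at 8.00 min its share is 98.5%, with target 0.214% beside isomer 13.7%.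

Readings and results are simulated with made-up constants, noise included.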